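**Retrosynthetic overview**

1. The target is the 2,3-trans flavan-3-ol (2S,3R)-gallocatechin 7-O-gallate. The end-game is hydrogenolysis of seven benzyl ethers, preceded by stereoretentive oxidation of a C3–B bond to C3–OH.
2. The strategy rests on ring C, a dihydropyran whose O1–C2 and C3–C4 bonds flank the trans C2/C3 pair and whose C4 is a methylene on ring A carbon C4a, ortho to the O1-bearing C8a. Cutting both bonds at once gives a ring A ortho-quinone methide (from a salicyl alcohol that already carries the gallate on the future O7) and a ring B (E)-styrylboronate, joined by a chiral phosphoric acid catalysed oxa-[4+2].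
3. Ring A piece: 2,4,6-trihydroxybenzaldehyde, bis-methoxymethylation, benzylation of the chelated hydroxyl, acetal removal, acylation of the para hydroxyl with tribenzylgalloyl chloride, NaBH4. In the trihydroxy aldehyde only one ortho hydroxyl is chelated at a time, so direct para-acylation is not reliable; after this detour the para hydroxyl is the only unchelated one.
4. Ring B piece: 3,4,5-tris(benzyloxy)benzaldehyde, boron-Wittig olefination with bis(pinacolboryl)methane.
5. Ring order: rings A, B and the galloyl ring are bought as arenes; ring C is the only ring formed, in the key step.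

Key step: step 8

Remark: the target is read as (2S,3R), 2,3-trans; the boron intermediate has the same spatial arrangement but is labelled (2R,3R) because boron ranks below carbon.

**Route**

Step 1
Reactants: 1 2,4,6-trihydroxybenzaldehyde
Product: 2 2-hydroxy-4,6-bis(methoxymethoxy)benzaldehyde
Conditions: MOMCl (2.1 equiv), i-Pr2NEt, CH2Cl2, 0 °C → rt
Reagents that add atoms: chloromethyl methyl ether, COCCl
Why: Williamson-type O-alkylation takes the para hydroxyl and one ortho hydroxyl, whereas the second ortho hydroxyl then sits in a hydrogen bond to the formyl oxygen and is left free.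

Step 2
Reactants: 2 2-hydroxy-4,6-bis(methoxymethoxy)benzaldehyde
Product: 3 2-(benzyloxy)-4,6-bis(methoxymethoxy)benzaldehyde
Conditions: BnBr, K2CO3, DMF, 60 °C
Reagents that add atoms: benzyl bromide, BrCc1ccccc1
Why: Williamson etherification in warm DMF alkylates the remaining chelated phenol, and the acetals and the aldehyde are inert to these conditions.

Step 3
Reactants: 3 2-(benzyloxy)-4,6-bis(methoxymethoxy)benzaldehyde
Product: 4 2-(benzyloxy)-4,6-dihydroxybenzaldehyde
Conditions: 3 M HCl, MeOH/THF, 50 °C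
Reagents that add atoms: none
Why: Acid-catalysed transacetalisation with methanol removes both methoxymethyl ethers while the benzyl ether survives, leaving a diol whose para hydroxyl is free and whose single ortho hydroxyl is chelated to the formyl group.

Step 4
Reactants: 5 3,4,5-tris(benzyloxy)benzoic acid
Product: 6 3,4,5-tris(benzyloxy)benzoyl chloride
Conditions: (COCl)2, N,N-dimethylformamide (cat.), CH2Cl2, 0 °C → rt
Reagents that add atoms: oxalyl chloride, O=C(Cl)C(=O)Cl
Why: Acid chloride formation through the Vilsmeier-type chloroiminium salt is clean because the by-products are gases and the benzyl ethers are untouched.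

Step 5
Reactants: 4 2-(benzyloxy)-4,6-dihydroxybenzaldehyde; 6 3,4,5-tris(benzyloxy)benzoyl chloride
Product: 7 3-(benzyloxy)-4-formyl-5-hydroxyphenyl 3,4,5-tris(benzyloxy)benzoate
Conditions: 6 (1.0 equiv), Et3N (1.1 equiv), CH2Cl2, −20 → 0 °C
Reagents that add atoms: none
Why: O-acylation of a phenol with an acid chloride and amine base goes to the more acidic, unchelated para hydroxyl (as in the 4-O-selective acylation of 2,4-dihydroxybenzaldehydes), which fixes the gallate on the oxygen that becomes O7.

Step 6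
Reactants: 7 3-(benzyloxy)-4-formyl-5-hydroxyphenyl 3,4,5-tris(benzyloxy)benzoate
Product: 8 3-(benzyloxy)-5-hydroxy-4-(hydroxymethyl)phenyl 3,4,5-tris(benzyloxy)benzoate
Conditions: NaBH4 (1 equiv), THF/EtOH, −20 °C, 20 min; pH 7 phosphate buffer; used without storage
Reagents that add atoms: none
Why: Borohydride reduction of the aldehyde is far faster than attack on the aryl ester with one equivalent of hydride at low temperature, and the short time and neutral quench keep the electron-rich salicyl alcohol from ionising.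

Step 7
Reactants: 9 3,4,5-tris(benzyloxy)benzaldehyde; 10 2,2'-methylenebis(4,4,5,5-tetramethyl-1,3,2-dioxaborolane) [bis(pinacolboryl)methane]
Product: 13 (E)-4,4,5,5-tetramethyl-2-{2-[3,4,5-tris(benzyloxy)phenyl]ethenyl}-1,3,2-dioxaborolane, via lithiated bis(pinacolboryl)methane 11 (not isolated), via lithium 2,2-diboryl-1-arylethoxide 12 (not isolated)
Conditions: n-BuLi, 2,2,6,6-tetramethylpiperidine, THF, 0 °C; 10, 0 °C; then 9, −78 °C → rt
Reagents that add atoms: none
Why: Boron-Wittig olefination, in which the α-boryl carbanion 11 adds to the non-enolisable aldehyde and the adduct 12 loses a boron–oxygen unit by syn elimination to give the (E)-alkenylboronate.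

Step 8
Reactants: 8 3-(benzyloxy)-5-hydroxy-4-(hydroxymethyl)phenyl 3,4,5-tris(benzyloxy)benzoate; 13 (E)-4,4,5,5-tetramethyl-2-{2-[3,4,5-tris(benzyloxy)phenyl]ethenyl}-1,3,2-dioxaborolane
Product: 15 (2R,3R)-5-(benzyloxy)-3-(4,4,5,5-tetramethyl-1,3,2-dioxaborolan-2-yl)-2-[3,4,5-tris(benzyloxy)phenyl]-3,4-dihydro-2H-chromen-7-yl 3,4,5-tris(benzyloxy)benzoate (2,3-trans), via ring A ortho-quinone methide 14 (not isolated)
Conditions: (R)-3,3'-bis(2,4,6-triisopropylphenyl)-1,1'-binaphthyl-2,2'-diyl hydrogen phosphate (10 mol %), 5 Å MS, PhMe, 0 °C → rt; 8 added over 6 h to 13 (3 equiv)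
Reagents that add atoms: none
Why: Proposed new method: the phosphoric acid ionises the benzylic C–OH of electron-rich ring A to ortho-quinone methide 14, which stays hydrogen-bonded or ion-paired to the chiral phosphate, and the boron-bearing alkene carbon of 13 attacks the exocyclic CH2 (C3–C4) because the positive charge then develops at the aryl-bearing carbon, which the ring A oxygen captures (O1–C2) in the same asynchronous event. The closest known reaction type is the chiral phosphoric acid catalysed inverse-demand oxa-[4+2] of in situ ortho-quinone methides with styrenes, vinylindoles and enol ethers, where an alkenylboronate has not yet served as the 2π partner. Ring C closes as the six-membered ring of this intermolecular [4+2], C3–C4 leading and O1–C2 following, with no separate cyclisation. C2 and C3 are set together: their trans relation follows from the (E) geometry of 13 carried suprafacially into the ring (aryl and boron both equatorial), and their absolute sense from the alkene face admitted by the 3,3'-aryl pocket of the phosphate, which must be established by experiment, the (S)-acid being taken if the (R)-acid gives the other hand. The step needs regioselectivity (secured by aryl stabilisation of the C2 cation, reinforced by the β C–B bond), retention of boron (secured by the pinacol ester, which does not exchange onto the ring A phenol and so stays out of the known boronate 1,4-transfer that expels boron) and suppression of self-alkylation of ring A by 14 (slow addition of 8 to excess 13, helped by the deactivating gallate on ring A).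

Step 9
Reactants: 15 (2R,3R)-5-(benzyloxy)-3-(4,4,5,5-tetramethyl-1,3,2-dioxaborolan-2-yl)-2-[3,4,5-tris(benzyloxy)phenyl]-3,4-dihydro-2H-chromen-7-yl 3,4,5-tris(benzyloxy)benzoate
Product: 17 (2S,3R)-5-(benzyloxy)-3-hydroxy-2-[3,4,5-tris(benzyloxy)phenyl]-3,4-dihydro-2H-chromen-7-yl 3,4,5-tris(benzyloxy)benzoate, via C3 pinacol borate ester 16 (not isolated)
Conditions: NaBO3·4H2O (3 equiv), THF/H2O, 0 °C → rt
Reagents that add atoms: sodium perborate tetrahydrate, [Na+].[O-]OB=O.O.O.O.O
Why: Oxidation of the carbon–boron bond through a peroxoborate ate complex moves C3 from boron to oxygen with retention, so the hydroxyl stays trans to the C2 aryl group, and mild perborate is chosen over NaOH/H2O2 to spare the aryl gallate.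

Step 10
Reactants: 17 (2S,3R)-5-(benzyloxy)-3-hydroxy-2-[3,4,5-tris(benzyloxy)phenyl]-3,4-dihydro-2H-chromen-7-yl 3,4,5-tris(benzyloxy)benzoate
Product: 18 (2S,3R)-3,5-dihydroxy-2-(3,4,5-trihydroxyphenyl)-3,4-dihydro-2H-chromen-7-yl 3,4,5-trihydroxybenzoate
Conditions: H2 (1 atm), Pd(OH)2/C, THF/MeOH, rt; filtration under Ar
Reagents that add atoms: none
Why: Hydrogenolysis of the seven aryl benzyl ethers at 1 atm leaves the aryl ester, the flavan C2–O1 bond and both stereocentres untouched, as is usual for benzylated catechin gallates.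

**Compound list**

1 | 2,4,6-trihydroxybenzaldehyde | O=Cc1c(O)cc(O)cc1O | starting material
2 | 2-hydroxy-4,6-bis(methoxymethoxy)benzaldehyde | O=Cc1c(O)cc(OCOC)cc1OCOC | intermediate
3 | 2-(benzyloxy)-4,6-bis(methoxymethoxy)benzaldehyde | O=Cc1c(OCc2ccccc2)cc(OCOC)cc1OCOC | intermediate
4 | 2-(benzyloxy)-4,6-dihydroxybenzaldehyde | O=Cc1c(OCc2ccccc2)cc(O)cc1O | intermediate
5 | 3,4,5-tris(benzyloxy)benzoic acid | OC(=O)c1cc(OCc2ccccc2)c(OCc2ccccc2)c(OCc2ccccc2)c1 | starting material
6 | 3,4,5-tris(benzyloxy)benzoyl chloride | ClC(=O)c1cc(OCc2ccccc2)c(OCc2ccccc2)c(OCc2ccccc2)c1 | intermediate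
7 | 3-(benzyloxy)-4-formyl-5-hydroxyphenyl 3,4,5-tris(benzyloxy)benzoate | O=Cc1c(O)cc(OC(=O)c2cc(OCc3ccccc3)c(OCc3ccccc3)c(OCc3ccccc3)c2)cc1OCc1ccccc1 | intermediate
8 | 3-(benzyloxy)-5-hydroxy-4-(hydroxymethyl)phenyl 3,4,5-tris(benzyloxy)benzoate | OCc1c(O)cc(OC(=O)c2cc(OCc3ccccc3)c(OCc3ccccc3)c(OCc3ccccc3)c2)cc1OCc1ccccc1 | intermediate
9 | 3,4,5-tris(benzyloxy)benzaldehyde | O=Cc1cc(OCc2ccccc2)c(OCc2ccccc2)c(OCc2ccccc2)c1 | starting material
10 | 2,2'-methylenebis(4,4,5,5-tetramethyl-1,3,2-dioxaborolane) | CC1(C)OB(CB2OC(C)(C)C(C)(C)O2)OC1(C)C | starting material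
11 | [bis(4,4,5,5-tetramethyl-1,3,2-dioxaborolan-2-yl)methyl]lithium | [Li]C(B1OC(C)(C)C(C)(C)O1)B1OC(C)(C)C(C)(C)O1 | intermediate
12 | lithium 2,2-bis(4,4,5,5-tetramethyl-1,3,2-dioxaborolan-2-yl)-1-[3,4,5-tris(benzyloxy)phenyl]ethoxide (racemic) | [Li]OC(c1cc(OCc2ccccc2)c(OCc2ccccc2)c(OCc2ccccc2)c1)C(B1OC(C)(C)C(C)(C)O1)B1OC(C)(C)C(C)(C)O1 | intermediate
13 | (E)-4,4,5,5-tetramethyl-2-{2-[3,4,5-tris(benzyloxy)phenyl]ethenyl}-1,3,2-dioxaborolane | CC1(C)OB(/C=C/c2cc(OCc3ccccc3)c(OCc3ccccc3)c(OCc3ccccc3)c2)OC1(C)C | intermediate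
14 | 5-(benzyloxy)-4-methylidene-3-oxocyclohexa-1,5-dien-1-yl 3,4,5-tris(benzyloxy)benzoate (ring A ortho-quinone methide) | C=C1C(=O)C=C(OC(=O)c2cc(OCc3ccccc3)c(OCc3ccccc3)c(OCc3ccccc3)c2)C=C1OCc1ccccc1 | intermediate
15 | (2R,3R)-5-(benzyloxy)-3-(4,4,5,5-tetramethyl-1,3,2-dioxaborolan-2-yl)-2-[3,4,5-tris(benzyloxy)phenyl]-3,4-dihydro-2H-chromen-7-yl 3,4,5-tris(benzyloxy)benzoate | O=C(Oc1cc(OCc3ccccc3)c2c(c1)O[C@@H](c3cc(OCc4ccccc4)c(OCc4ccccc4)c(OCc4ccccc4)c3)[C@H](B3OC(C)(C)C(C)(C)O3)C2)c1cc(OCc2ccccc2)c(OCc2ccccc2)c(OCc2ccccc2)c1 | intermediate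
16 | (2S,3R)-5-(benzyloxy)-3-[(4,4,5,5-tetramethyl-1,3,2-dioxaborolan-2-yl)oxy]-2-[3,4,5-tris(benzyloxy)phenyl]-3,4-dihydro-2H-chromen-7-yl 3,4,5-tris(benzyloxy)benzoate | O=C(Oc1cc(OCc3ccccc3)c2c(c1)O[C@@H](c3cc(OCc4ccccc4)c(OCc4ccccc4)c(OCc4ccccc4)c3)[C@H](OB3OC(C)(C)C(C)(C)O3)C2)c1cc(OCc2ccccc2)c(OCc2ccccc2)c(OCc2ccccc2)c1 | intermediate
17 | (2S,3R)-5-(benzyloxy)-3-hydroxy-2-[3,4,5-tris(benzyloxy)phenyl]-3,4-dihydro-2H-chromen-7-yl 3,4,5-tris(benzyloxy)benzoate | O=C(Oc1cc(OCc3ccccc3)c2c(c1)O[C@@H](c3cc(OCc4ccccc4)c(OCc4ccccc4)c(OCc4ccccc4)c3)[C@H](O)C2)c1cc(OCc2ccccc2)c(OCc2ccccc2)c(OCc2ccccc2)c1 | intermediate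
18 | (2S,3R)-3,5-dihydroxy-2-(3,4,5-trihydroxyphenyl)-3,4-dihydro-2H-chromen-7-yl 3,4,5-trihydroxybenzoate | O=C(Oc1cc(O)c2c(c1)O[C@@H](c1cc(O)c(O)c(O)c1)[C@H](O)C2)c1cc(O)c(O)c(O)c1 | target

**Step count**

Total steps: 10. Longest linear sequence: 8 (steps 1, 2, 3, 5, 6, 8, 9, 10).

**Steps most likely to fail**

Step 8. Three processes threaten it. First, the β-boryl styrene may be too weak a nucleophile (the flanked 4-benzyloxy group of ring B is twisted and donates poorly), so that 14 instead alkylates free ring A positions of 8 or 15 and oligomerises. Second, boron may be lost by ipso-substitution after the C3–C4 bond forms, opening the ring to a cinnamylphenol. Third, facial discrimination by the phosphate may be weak. The fallback uses known chemistry, sets out from 7 and 13 and returns at 15. Boronate 13 is cleaved with NaIO4 and NH4OAc in acetone/water to (E)-2-[3,4,5-tris(benzyloxy)phenyl]ethenylboronic acid F1. F1 is condensed with salicylaldehyde 7 and dibenzylamine (20 mol %) in toluene at 80 °C (Petasis-type alkenyl transfer, loss of amine, oxa-6π closure) to racemic 5-(benzyloxy)-2-[3,4,5-tris(benzyloxy)phenyl]-2H-chromen-7-yl 3,4,5-tris(benzyloxy)benzoate F2. Enantioselective protoboration of the styrene-type C3=C4 bond of F2 follows: CuCl, 1,2-bis[(2S,5S)-2,5-diphenylphospholan-1-yl]ethane or its antipode, NaOC(CH3)3 (cat.), bis(pinacolato)diboron (0.55 equiv), MeOH, THF. It is run as a kinetic resolution that consumes the (R)-chromene and places boron on C3 anti to the C2 aryl group, giving 15. At most half of F2 is converted; the slow enantiomer is recovered.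

Step 9. Peroxoborate may perhydrolyse the aryl gallate faster than it oxidises the hindered secondary boronate, giving mixtures of ester and phenol. The fallback sets out from 15 and returns at 17, and accepts the cleavage. NaOH/H2O2 in THF/EtOH at 0 °C oxidises the C–B bond and removes the ester in one operation, giving (2S,3R)-5-(benzyloxy)-2-[3,4,5-tris(benzyloxy)phenyl]-3,4-dihydro-2H-chromene-3,7-diol F3, with acid 5 recovered. The 7-phenol of F3 is then re-acylated selectively over the secondary C3 alcohol with 6 (1.0 equiv), Et3N, CH2Cl2 at −20 °C without an acyl-transfer catalyst, to give 17.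

Step 6. Under the basic hydride medium the phenoxide of the product may expel the benzylic oxygen to form the quinone methide early. That leads to over-reduction to the methyl arene or to oligomerisation on isolation, and alcoholysis of the aryl ester may compete. The fallback sets out from 7 and returns at 8, and removes the free phenol during the reduction. Silylation of 7 (t-BuMe2SiOTf, 2,6-lutidine, CH2Cl2, −78 °C) gives 3-(benzyloxy)-5-[(tert-butyldimethylsilyl)oxy]-4-formylphenyl 3,4,5-tris(benzyloxy)benzoate F4. NaBH4 in THF/EtOH at −20 °C then gives the storable 3-(benzyloxy)-5-[(tert-butyldimethylsilyl)oxy]-4-(hydroxymethyl)phenyl 3,4,5-tris(benzyloxy)benzoate F5; a silyl shift to the benzylic oxygen would be harmless. Et3N·3HF in THF at 0 °C releases 8 immediately before step 8.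

**Further compounds**

F1 | step 8 | (E)-2-[3,4,5-tris(benzyloxy)phenyl]ethenylboronic acid | OB(O)/C=C/c1cc(OCc2ccccc2)c(OCc2ccccc2)c(OCc2ccccc2)c1
F2 | step 8 | racemic 5-(benzyloxy)-2-[3,4,5-tris(benzyloxy)phenyl]-2H-chromen-7-yl 3,4,5-tris(benzyloxy)benzoate | O=C(Oc1cc(OCc3ccccc3)c2c(c1)OC(c3cc(OCc4ccccc4)c(OCc4ccccc4)c(OCc4ccccc4)c3)C=C2)c1cc(OCc2ccccc2)c(OCc2ccccc2)c(OCc2ccccc2)c1
F3 | step 9 | (2S,3R)-5-(benzyloxy)-2-[3,4,5-tris(benzyloxy)phenyl]-3,4-dihydro-2H-chromene-3,7-diol | Oc1cc(OCc3ccccc3)c2c(c1)O[C@@H](c3cc(OCc4ccccc4)c(OCc4ccccc4)c(OCc4ccccc4)c3)[C@H](O)C2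
F4 | step 6 | 3-(benzyloxy)-5-[(tert-butyldimethylsilyl)oxy]-4-formylphenyl 3,4,5-tris(benzyloxy)benzoate | O=Cc1c(O[Si](C)(C)C(C)(C)C)cc(OC(=O)c2cc(OCc3ccccc3)c(OCc3ccccc3)c(OCc3ccccc3)c2)cc1OCc1ccccc1
F5 | step 6 | 3-(benzyloxy)-5-[(tert-butyldimethylsilyl)oxy]-4-(hydroxymethyl)phenyl 3,4,5-tris(benzyloxy)benzoate | OCc1c(O[Si](C)(C)C(C)(C)C)cc(OC(=O)c2cc(OCc3ccccc3)c(OCc3ccccc3)c(OCc3ccccc3)c2)cc1OCc1ccccc1
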